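## Structural features

The target is a linear diarylheptanoid (chain C1 to C7) folded into a 2,4,6-trisubstituted oxane. The ring oxygen O1 joins C1 and C5; C1 carries the 4-hydroxy-3-methoxyphenyl (guaiacyl) ring, C3 a free secondary hydroxyl, and C5 the exocyclic carbinol C6, whose neighbour C7 is the benzylic CH2 of the 4-hydroxyphenyl ring. There are four stereocentres, C1 (S), C3 (R), C5 (S) and C6 (R). C5 and C6 are adjacent and carry their oxygens anti to each other, while C1, C3 and C5 are spaced 1,3 around the ring. On the ring the C3 hydroxyl is cis to the C5 side chain and the guaiacyl group is trans to both, so this is the 2,6-trans oxane with an axial aryl group in the chair that keeps the other two substituents equatorial, the less stable arrangement at C1. The C1–O1 bond is a para-oxygenated benzylic ether: it ionises under acid (which would drain the trans ring into the cis one) and is open to hydrogenolysis. The phenols are oxidation-prone, and an alpha-oxygenated aldehyde used to bring in C6 can epimerise. The real difficulty is the anti C5/C6 pair next to the ring together with the kinetic placement of the aryl group at C1. The key step uses the fact that the C3 oxygen is 1,3 to both ether carbons C1 and C5: this is the oxidation pattern of a 2,3-dihydro-4H-pyran-4-one (C3 carbonyl, C1=C2 enol ether, O1, C5), which arises from an aldehyde at C5 and a four-carbon 1-methoxy-3-silyloxydiene supplying C1 to C4.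

## Logic of the disconnections

**20 back to 19 and 18.** The bonds cut are the two aryl O–CH2Ph bonds (20 to 19) and the two O–Si bonds at C3 and C6 (19 to 18). The cut is protective: both carbinols and both phenols must be masked during the Lewis acid and organometallic steps. The gain is that the free para-hydroxybenzylic ether exists only in the final operation. The demand is that hydrogenolysis distinguishes aryl benzyl ethers from the ring C1–O1 bond, and that fluoride is applied while the phenols are still capped.

**18 back to 13 and 15 (through 16 and 17).** The bond cut is C1–C(aryl). It is cut here because this bond defines the difficult trans relationship: an aryl nucleophile adding to the ring oxocarbenium ion enters axially, anti to the C5 chain, under kinetic control. The gain is convergence and the reduction of C1 to an anomeric leaving group of no stereochemical consequence. The demand is a leaving group that ionises under mild Lewis acidity and a carbon nucleophile that is neither basic enough to deprotonate the cation nor reactive towards silyl and benzyl ethers.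

**13 back to 12, 11 and 10.** The bonds cut are C1–S with C2–H (13 to 12), O–Si at C3 (12 to 11) and C3–H (11 to 10). The reason is that an anomeric sulfone is the HX adduct of an enol ether, and an enol ether with an allylic oxygen is the 1,2-reduction product of a vinylogous ester. C3 is thus set on a rigid enone while C1 is still sp2. The gain is that all ring stereochemistry is derived from C5 alone. The demands are 1,2- rather than 1,4-reduction with axial hydride delivery, and protonation of the enol ether at C2 without loss of the allylic C3 oxygen.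

**10 back to 7 and 8.** The bonds cut are C4–C5 and O1–C1. The 1,3-dioxygen pattern around C3 makes this the natural cut: one operation closes the ring, forms two skeletal bonds and creates C5. The gain is a three-carbon chiral-pool fragment plus a commercial four-carbon diene. The demand is anti (Felkin–Anh) facial selectivity at the aldehyde, which calls for a non-chelating Lewis acid, a poorly donating silyl ether at C6, and conditions that do not epimerise C6.

**7 back to 6, 5, 4 and 1.** These are changes of oxidation level at C5 (7 to 6), the O–Si bond (6 to 5), the ester O–CH3 bond (5 to 4) and exchange of the C6–O bond for C6–N (4 to 1). The reason is that C6 with its configuration and the whole C5–C7 aryl unit are already present in the D-amino acid. The gain is that no asymmetric step is needed for C6. The demands are net retention in the diazotisation (through 2 and 3), a reduction that stops at the aldehyde, and use of 7 without storage.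

**15 back to 14.** The bond cut is the phenolic O–CH2Ph bond. The phenol must be masked before metalation. The demand is only a clean O-alkylation.

## Other disconnections considered

**Alternative 1:** The cut is C2–C3 and C3–C4, with C3 as a twofold acyl anion equivalent, the silyl dithiane A1, placed between the aryl oxirane A2 (C1–C2) and the benzyloxy epoxide A3 (C4–C7).
- **Forward key step:** lithiated A1 would open A2 at its CH2 terminus. HMPA would then trigger a 1,4-Brook shift of silicon to the new C1 alkoxide, unveiling a second dithiane anion that opens A3 at its CH2 terminus. The product A4 holds the full chain with C1 silylated, C5 free and C3 masked.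
- **Completion:** sulfonylation at C5, unmasking of the C1 hydroxyl, ether closure with inversion at C5, dithiane removal, reduction at C3 and debenzylation.
- **In its favour:** two C–C bonds and the whole C1–C7 skeleton arise in one flask, and the two hydroxyls come out differentiated. C1 and C5 are fixed by separately made enantiopure epoxides. The ring is closed by SN2 at the non-benzylic C5, so the trans ring follows from stereospecific inversion and not from a kinetic preference; on this point it is better than the chosen plan.
- **Against it here:**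
  - A2 is an electron-rich aryl oxirane, in which attack at the benzylic carbon competes.
  - A3 needs the syn C5/C6 pair, so the 1,2-induction problem returns in the opposite sense or a separate asymmetric oxidation sequence is needed.
  - HMPA is required.
  - Displacement at a secondary carbon flanked by the C6 benzyloxy group is slow and elimination competes.
  - C3 would be set last by reducing a 2,6-trans oxan-4-one whose axial aryl group shields the face the hydride must use; this is less secure than reduction of enone 10.
- **Comparison:** on structure the two plans are equal in that both can draw C6 from the same chiral pool. On mechanism it is better at C1 and weaker at C3. On step economy, two epoxide syntheses plus about six steps after A4 make it clearly longer.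

**Alternative 2:** The cut is O1–C1, made under thermodynamic control on a substrate in which the C3 oxygen and C6 are tied as a gamma-lactone.
- **Forward key step:** mild acid would ionise the benzylic alcohol of the cis hydroxy lactone A5 (either C1 epimer). Reversible capture of the cation by the C5 hydroxyl gives the bicyclic lactone A6. Because the lactone bridge forces the C3 and C5 substituents diaxial on the new oxane, the aryl group is equatorial (exo) in the most stable isomer, and this is the 2,6-trans relationship.
- **In its favour:** the lability of the C1–O1 bond becomes the control element. The closure is stereoconvergent and self-correcting, so no stereocontrol is needed when C1 is first made. The cis C3/C5 relationship is locked by the bridge. At C1 this is better than the chosen plan, which depends on a kinetic axial attack.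
- **Against it here:**
  - C6 is a carbonyl carbon in A6, so the C6–C7 bond and the C6 stereocentre must be made afterwards. That means a benzylic organometallic addition to a lactone (over-addition, homocoupling of the reagent) and a ketone reduction relying on 1,2-induction from C5.
  - Once the bridge is opened the aryl group is axial again and every later step must avoid acid.
  - A5 itself needs an enantioselective synthesis.
- **Comparison:** on structure the chosen plan is better at C6 (chiral pool against late induction). On mechanism the alternative is better at C1 and equal at C3. On step economy it is probably equal or somewhat longer.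

**Alternative 3:** The cut is C3–C4 and O1–C5 through a 2-isoxazoline, from the ketal-protected oxime A7 (C1–C3 with the aryl ring) and the (R)-allylic silyl ether A8 (C4–C7).
- **Forward key step:** NaOCl would convert A7 into its nitrile oxide, which adds to the terminal alkene of A8 with oxygen at C5. The allylic stereocentre directs the face (alkoxy group inside, oxygen entering anti), giving A9.
- **Completion:** reductive N–O cleavage of A9, hydroxyl-directed anti reduction at C3, ketal removal and closure of O1–C1.
- **In its favour:** the conditions are neutral, so C6 is not at risk. A8 is one methylenation away from 7. Regiochemistry is secure. C3 can be set by an acyclic 1,3-anti directed reduction, which is the equal of the Luche step and independent of ring conformation.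
- **Against it here:**
  - Facial selectivity of nitrile oxide additions to acyclic allylic ethers is usually only moderate.
  - The central problem at C1 is left open. Reductive etherification of the unmasked aryl ketone would deliver hydride axially and give the cis ring. The trans ring would need a reagent-controlled reduction at C1 and an invertive closure at a benzylic carbon that prefers to ionise.
- **Comparison:** on structure it is equal for C5 and C6. On mechanism it is equal or better at C3, weaker at C5 and much weaker at C1. On step economy it is longer, since A7 needs its own sequence and about five steps follow A9.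

Key step: step 5

Remark on the chemistry: chain numbering C1 to C7 is used for all intermediates. The configurations of 7 (R) and 10 (ring carbon S, carbinol carbon R) were re-derived from the target and are consistent with it, so no structure needs correcting. The one design change is that the phenol benzyl ether is bought in with the amino acid (O-benzyl-D-tyrosine), which removes a phenol alkylation and the risk of ring nitrosation during diazotisation.

## Route

Step 1
Reactants: 1 O-benzyl-D-tyrosine
Product: 4 (R)-3-[4-(benzyloxy)phenyl]-2-hydroxypropanoic acid, via diazonium carboxylate 2 (not isolated), via alpha-lactone 3 (not isolated)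
Conditions: NaNO2, 1 M H2SO4, 1,4-dioxane–H2O, 0 °C → rt
Reagents that add atoms: water, O
Why: Diazotisation of an alpha-amino acid: the carboxylate displaces N2 from 2 with inversion to give 3, and water opens 3 at the alkyl carbon with a second inversion, so C6 keeps the (R) configuration (net retention); the aryl benzyl ether is inert to cold dilute acid.

Step 2
Reactants: 4 (R)-3-[4-(benzyloxy)phenyl]-2-hydroxypropanoic acid
Product: 5 methyl (R)-3-[4-(benzyloxy)phenyl]-2-hydroxypropanoate
Conditions: MeOH, H2SO4 (cat.), reflux
Reagents that add atoms: methanol, CO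
Why: Fischer esterification; the carbinol stereocentre is not enolised under acid, and the ester is the handle for partial reduction.

Step 3
Reactants: 5 methyl (R)-3-[4-(benzyloxy)phenyl]-2-hydroxypropanoate
Product: 6 methyl (R)-3-[4-(benzyloxy)phenyl]-2-[(tert-butyldimethylsilyl)oxy]propanoate
Conditions: TBSCl, imidazole, DMF, rt
Reagents that add atoms: tert-butyldimethylsilyl chloride, CC(C)(C)[Si](C)(C)Cl
Why: Standard imidazole-mediated silylation of a secondary alcohol; the bulky, weakly basic silyl ether later rules out chelation in the key step.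

Step 4
Reactants: 6 methyl (R)-3-[4-(benzyloxy)phenyl]-2-[(tert-butyldimethylsilyl)oxy]propanoate
Product: 7 (R)-3-[4-(benzyloxy)phenyl]-2-[(tert-butyldimethylsilyl)oxy]propanal
Conditions: (i-Bu)2AlH (1.1 equiv), CH2Cl2, −78 °C; MeOH, then aq. potassium sodium tartrate
Reagents that add atoms: none
Why: Partial reduction of an alpha-alkoxy ester: the aluminium hemiacetal is stable at −78 °C and releases the aldehyde only on work-up; 7 is used at once without chromatography to avoid epimerisation at C6.

Step 5
Reactants: 7 (R)-3-[4-(benzyloxy)phenyl]-2-[(tert-butyldimethylsilyl)oxy]propanal; 8 Danishefsky's diene, (E)-1-methoxy-3-[(trimethylsilyl)oxy]buta-1,3-diene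
Product: 10 (2S)-2-[(1R)-2-[4-(benzyloxy)phenyl]-1-[(tert-butyldimethylsilyl)oxy]ethyl]-2,3-dihydro-4H-pyran-4-one, via Mukaiyama aldol adduct 9 (not isolated)
Conditions: 8 (1.5 equiv), BF3·OEt2 (1.1 equiv), CH2Cl2, −78 °C; then TFA, 0 °C (same flask); aq. NaHCO3
Reagents that add atoms: none
Why: This is the Lewis acid-promoted cyclocondensation of a 1-methoxy-3-silyloxybutadiene with an aldehyde (hetero-Diels–Alder reaction in its Mukaiyama aldol variant), a known reaction of alpha-oxygenated aldehydes. BF3 binds the aldehyde oxygen and the unsubstituted terminus of 8 (future C4) attacks through an open transition state, forming C4–C5 and giving 9 after loss of the trimethylsilyl group. The new stereocentre C5 is controlled by C6 through the polar Felkin–Anh conformer: the C6–OSi bond stands perpendicular to the carbonyl, the nucleophile enters anti to it and past the hydrogen, so the C5 oxygen ends anti to the C6 oxygen, (5S) from the (6R) aldehyde. TFA then closes the ring: the C5 hydroxyl adds to the methoxy-bearing enone carbon C1 in a 6-endo-trig conjugate addition (O1–C1) and methanol is eliminated, leaving the vinylogous ester. The selectivity the step needs is facial (anti against syn at C5); it is secured by the monodentate BF3, the non-coordinating solvent and the bulky, poorly donating silyl ether, which together exclude the chelate that would give the syn isomer. The low temperature protects the epimerisable C6 centre, and the short acid treatment at 0 °C leaves the secondary silyl ether and the aryl benzyl ether intact.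

Step 6
Reactants: 10 (2S)-2-[(1R)-2-[4-(benzyloxy)phenyl]-1-[(tert-butyldimethylsilyl)oxy]ethyl]-2,3-dihydro-4H-pyran-4-one
Product: 11 (2S,4S)-2-[(1R)-2-[4-(benzyloxy)phenyl]-1-[(tert-butyldimethylsilyl)oxy]ethyl]-3,4-dihydro-2H-pyran-4-ol
Conditions: NaBH4, CeCl3·7H2O, MeOH, −78 → −20 °C
Reagents that add atoms: none
Why: Luche 1,2-reduction of a vinylogous ester: CeCl3 suppresses conjugate reduction, and the hydride adds axially to the half-chair that holds the C5 chain pseudo-equatorial, giving the pseudo-equatorial C3 hydroxyl cis to that chain.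

Step 7
Reactants: 11 (2S,4S)-2-[(1R)-2-[4-(benzyloxy)phenyl]-1-[(tert-butyldimethylsilyl)oxy]ethyl]-3,4-dihydro-2H-pyran-4-ol
Product: 12 (2S,4S)-2-[(1R)-2-[4-(benzyloxy)phenyl]-1-[(tert-butyldimethylsilyl)oxy]ethyl]-4-[(tert-butyldimethylsilyl)oxy]-3,4-dihydro-2H-pyran
Conditions: TBSCl, imidazole, DMF, rt
Reagents that add atoms: tert-butyldimethylsilyl chloride, CC(C)(C)[Si](C)(C)Cl
Why: Silylation under basic conditions that the acid-sensitive enol ether tolerates; a silyl ether at C3 is a poor leaving group, which disfavours allylic (Ferrier-type) ionisation in the next two steps, and it is removed together with the C6 silyl ether.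

Step 8
Reactants: 12 (2S,4S)-2-[(1R)-2-[4-(benzyloxy)phenyl]-1-[(tert-butyldimethylsilyl)oxy]ethyl]-4-[(tert-butyldimethylsilyl)oxy]-3,4-dihydro-2H-pyran
Product: 13 (4S,6S)-2-(benzenesulfonyl)-6-[(1R)-2-[4-(benzyloxy)phenyl]-1-[(tert-butyldimethylsilyl)oxy]ethyl]-4-[(tert-butyldimethylsilyl)oxy]oxane (mixture of C2 epimers)
Conditions: PhSO2H, CH2Cl2, 0 °C → rt
Reagents that add atoms: benzenesulfinic acid, O=S(O)c1ccccc1
Why: Addition of a sulfinic acid to an enol ether (anomeric sulfone formation): protonation at C2 gives the ring oxocarbenium ion, which the sulfinate captures through sulfur; the configuration at C1 is irrelevant because the sulfone ionises again in step 10.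

Step 9
Reactants: 14 4-bromo-2-methoxyphenol
Product: 15 1-(benzyloxy)-4-bromo-2-methoxybenzene
Conditions: BnBr, K2CO3, DMF, rt
Reagents that add atoms: benzyl bromide, BrCc1ccccc1
Why: Williamson ether synthesis on a phenol; the benzyl ether tolerates ArMgBr formation and is removed in the last step.

Step 10
Reactants: 13 (4S,6S)-2-(benzenesulfonyl)-6-[(1R)-2-[4-(benzyloxy)phenyl]-1-[(tert-butyldimethylsilyl)oxy]ethyl]-4-[(tert-butyldimethylsilyl)oxy]oxane; 15 1-(benzyloxy)-4-bromo-2-methoxybenzene
Product: 18 (2S,4R,6S)-2-[4-(benzyloxy)-3-methoxyphenyl]-6-[(1R)-2-[4-(benzyloxy)phenyl]-1-[(tert-butyldimethylsilyl)oxy]ethyl]-4-[(tert-butyldimethylsilyl)oxy]oxane, via arylmagnesium bromide 16 (not isolated), via arylzinc bromide 17 (not isolated)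
Conditions: 15, Mg, THF, reflux; ZnBr2, THF, 0 °C → rt; then 13, THF, rt; aq. NH4Cl
Reagents that add atoms: none
Why: Substitution of a 2-benzenesulfonyl cyclic ether by an organozinc reagent: the zinc and magnesium halides ionise the sulfone to the oxocarbenium ion, whose preferred half-chair holds the C3 silyloxy group and the C5 chain pseudo-equatorial, and 17 attacks along the axial trajectory through a chair-like transition state, anti to the C5 chain, setting C1 (S) with the aryl group trans to both substituents. The organozinc is too weakly basic to deprotonate the cation and does not touch silyl or benzyl ethers.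

Step 11
Reactants: 18 (2S,4R,6S)-2-[4-(benzyloxy)-3-methoxyphenyl]-6-[(1R)-2-[4-(benzyloxy)phenyl]-1-[(tert-butyldimethylsilyl)oxy]ethyl]-4-[(tert-butyldimethylsilyl)oxy]oxane
Product: 19 (2S,4R,6S)-2-[4-(benzyloxy)-3-methoxyphenyl]-6-[(1R)-2-[4-(benzyloxy)phenyl]-1-hydroxyethyl]oxan-4-ol
Conditions: Bu4NF, THF, rt → 40 °C
Reagents that add atoms: none
Why: Fluoride-induced cleavage of both secondary silyl ethers; it is run while both phenols are still benzylated, so no phenoxide para to the C1–O1 bond is formed under basic conditions.

Step 12
Reactants: 19 (2S,4R,6S)-2-[4-(benzyloxy)-3-methoxyphenyl]-6-[(1R)-2-[4-(benzyloxy)phenyl]-1-hydroxyethyl]oxan-4-ol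
Product: 20 (2S,4R,6S)-2-(4-hydroxy-3-methoxyphenyl)-6-[(1R)-1-hydroxy-2-(4-hydroxyphenyl)ethyl]oxan-4-ol
Conditions: H2 (1 atm), 10% Pd/C, EtOAc, rt
Reagents that add atoms: none
Why: Hydrogenolysis of aryl benzyl ethers over Pd/C in a neutral medium; cleavage of phenolic benzyl ethers is much faster than cleavage of the ring benzylic C1–O1 bond, so the reaction is stopped as soon as both benzyl groups are gone, and no stereocentre is touched.

## Compound list

1 | O-benzyl-D-tyrosine, (R)-2-amino-3-[4-(benzyloxy)phenyl]propanoic acid | N[C@H](Cc1ccc(OCc2ccccc2)cc1)C(=O)O | starting material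
2 | (R)-3-[4-(benzyloxy)phenyl]-2-diazoniopropanoate (diazonium carboxylate, formed in situ) | N#[N+][C@H](Cc1ccc(OCc2ccccc2)cc1)C(=O)[O-] | intermediate
3 | (S)-3-[4-(benzyloxy)benzyl]oxiran-2-one (alpha-lactone, formed in situ) | O=C1O[C@H]1Cc1ccc(OCc2ccccc2)cc1 | intermediate
4 | (R)-3-[4-(benzyloxy)phenyl]-2-hydroxypropanoic acid | O[C@H](Cc1ccc(OCc2ccccc2)cc1)C(=O)O | intermediate
5 | methyl (R)-3-[4-(benzyloxy)phenyl]-2-hydroxypropanoate | O[C@H](Cc1ccc(OCc2ccccc2)cc1)C(=O)OC | intermediate
6 | methyl (R)-3-[4-(benzyloxy)phenyl]-2-[(tert-butyldimethylsilyl)oxy]propanoate | CC(C)(C)[Si](C)(C)O[C@H](Cc1ccc(OCc2ccccc2)cc1)C(=O)OC | intermediate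
7 | (R)-3-[4-(benzyloxy)phenyl]-2-[(tert-butyldimethylsilyl)oxy]propanal | O=C[C@H](O[Si](C)(C)C(C)(C)C)Cc1ccc(OCc2ccccc2)cc1 | intermediate
8 | Danishefsky's diene, (E)-1-methoxy-3-[(trimethylsilyl)oxy]buta-1,3-diene | CO/C=C/C(=C)O[Si](C)(C)C | starting material
9 | (1E,5S,6R)-7-[4-(benzyloxy)phenyl]-6-[(tert-butyldimethylsilyl)oxy]-5-hydroxy-1-methoxyhept-1-en-3-one (aldol adduct, formed in situ) | CO/C=C/C(=O)C[C@H](O)[C@H](O[Si](C)(C)C(C)(C)C)Cc1ccc(OCc2ccccc2)cc1 | intermediate
10 | (2S)-2-[(1R)-2-[4-(benzyloxy)phenyl]-1-[(tert-butyldimethylsilyl)oxy]ethyl]-2,3-dihydro-4H-pyran-4-one | O=C1C=CO[C@@H](C1)[C@H](O[Si](C)(C)C(C)(C)C)Cc1ccc(OCc2ccccc2)cc1 | intermediate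
11 | (2S,4S)-2-[(1R)-2-[4-(benzyloxy)phenyl]-1-[(tert-butyldimethylsilyl)oxy]ethyl]-3,4-dihydro-2H-pyran-4-ol (OH cis to the side chain) | C1=C[C@@H](O)C[C@@H]([C@H](O[Si](C)(C)C(C)(C)C)Cc2ccc(OCc3ccccc3)cc2)O1 | intermediate
12 | (2S,4S)-2-[(1R)-2-[4-(benzyloxy)phenyl]-1-[(tert-butyldimethylsilyl)oxy]ethyl]-4-[(tert-butyldimethylsilyl)oxy]-3,4-dihydro-2H-pyran | C1=C[C@@H](O[Si](C)(C)C(C)(C)C)C[C@@H]([C@H](O[Si](C)(C)C(C)(C)C)Cc2ccc(OCc3ccccc3)cc2)O1 | intermediate
13 | (4S,6S)-2-(benzenesulfonyl)-6-[(1R)-2-[4-(benzyloxy)phenyl]-1-[(tert-butyldimethylsilyl)oxy]ethyl]-4-[(tert-butyldimethylsilyl)oxy]oxane (C2 epimers) | O=S(=O)(c1ccccc1)C1C[C@@H](O[Si](C)(C)C(C)(C)C)C[C@@H]([C@H](O[Si](C)(C)C(C)(C)C)Cc2ccc(OCc3ccccc3)cc2)O1 | intermediate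
14 | 4-bromo-2-methoxyphenol | COc1cc(Br)ccc1O | starting material
15 | 1-(benzyloxy)-4-bromo-2-methoxybenzene | COc1cc(Br)ccc1OCc1ccccc1 | intermediate
16 | [4-(benzyloxy)-3-methoxyphenyl]magnesium bromide (formed in situ) | COc1cc([Mg]Br)ccc1OCc1ccccc1 | intermediate
17 | [4-(benzyloxy)-3-methoxyphenyl]zinc bromide (formed in situ) | COc1cc([Zn]Br)ccc1OCc1ccccc1 | intermediate
18 | (2S,4R,6S)-2-[4-(benzyloxy)-3-methoxyphenyl]-6-[(1R)-2-[4-(benzyloxy)phenyl]-1-[(tert-butyldimethylsilyl)oxy]ethyl]-4-[(tert-butyldimethylsilyl)oxy]oxane | COc1cc([C@@H]2C[C@@H](O[Si](C)(C)C(C)(C)C)C[C@@H]([C@H](O[Si](C)(C)C(C)(C)C)Cc3ccc(OCc4ccccc4)cc3)O2)ccc1OCc1ccccc1 | intermediate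
19 | (2S,4R,6S)-2-[4-(benzyloxy)-3-methoxyphenyl]-6-[(1R)-2-[4-(benzyloxy)phenyl]-1-hydroxyethyl]oxan-4-ol | COc1cc([C@@H]2C[C@@H](O)C[C@@H]([C@H](O)Cc3ccc(OCc4ccccc4)cc3)O2)ccc1OCc1ccccc1 | intermediate
20 | (2S,4R,6S)-2-(4-hydroxy-3-methoxyphenyl)-6-[(1R)-1-hydroxy-2-(4-hydroxyphenyl)ethyl]oxan-4-ol | COc1cc([C@@H]2C[C@@H](O)C[C@@H]([C@H](O)Cc3ccc(O)cc3)O2)ccc1O | target

## Step count and least certain steps

Total step count: 12. Longest linear sequence: 11 steps (from 1 through steps 1 to 8 and 10 to 12); step 9 is the one-step side branch.

**Step 5 (key step).**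
- What may go wrong: insufficient facial discrimination at the aldehyde when the open transition state is poorly organised, together with partial epimerisation at C6 through enolisation of the Lewis acid-bound aldehyde.
- Fallback: the substrate-controlled, stepwise Lewis acid process is replaced by a catalyst-controlled concerted cycloaddition. Setting out from 7 and 8, the chiral chromium chloride complex [CrCl(L)] with 4 Å molecular sieves at room temperature should give the cycloadduct (6S)-6-[(1R)-2-[4-(benzyloxy)phenyl]-1-[(tert-butyldimethylsilyl)oxy]ethyl]-2-methoxy-4-[(trimethylsilyl)oxy]-5,6-dihydro-2H-pyran F1. The complex contains trivalent chromium; L is the dianion of the tridentate Schiff base from 3-(1-adamantyl)-2-hydroxy-5-methylbenzaldehyde and cis-1-aminoindan-2-ol, used as the enantiomer whose facial preference coincides with the Felkin–Anh face. Brief treatment with TFA in CH2Cl2 eliminates methanol and cleaves the silyl enol ether, returning to the route at 10.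

**Step 10.**
- What may go wrong: proton loss from the oxocarbenium ion (elimination of sulfinic acid back to the enol ether) outrunning aryl transfer, and incomplete axial selectivity.
- Fallback: the aryl group is introduced on the enone instead. Setting out from 10, rhodium-catalysed conjugate addition of commercial 4-benzyloxy-3-methoxyphenylboronic acid ([Rh(cod)2]BF4, monovalent rhodium, dioxane–H2O, heating) should deliver the aryl group to C1 anti to the C5 chain. This gives the ketone (2S,6S)-2-[4-(benzyloxy)-3-methoxyphenyl]-6-[(1R)-2-[4-(benzyloxy)phenyl]-1-[(tert-butyldimethylsilyl)oxy]ethyl]oxan-4-one F3. Reduction under conditions that favour the equatorial carbinol (SmI2, i-PrOH, THF) would give the alcohol (2S,4R,6S)-2-[4-(benzyloxy)-3-methoxyphenyl]-6-[(1R)-2-[4-(benzyloxy)phenyl]-1-[(tert-butyldimethylsilyl)oxy]ethyl]oxan-4-ol F4. Bu4NF then removes the C6 silyl ether, returning at 19.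
- This path is shorter but is not the first choice: C3 would be set on a ring with an axial aryl group, where the facial preference is less predictable than in the Luche reduction of 10.

**Step 8.**
- What may go wrong: ionisation of the allylic C3 silyloxy group (Ferrier-type rearrangement), hydrolysis of the oxocarbenium ion to the lactol, and slow capture by the weakly nucleophilic sulfinate.
- Fallback: sulfur is introduced as the far more nucleophilic thiol and oxidised afterwards. Setting out from 12, PhSH with catalytic PPh3·HBr in CH2Cl2 should give the thioacetal (4S,6S)-6-[(1R)-2-[4-(benzyloxy)phenyl]-1-[(tert-butyldimethylsilyl)oxy]ethyl]-4-[(tert-butyldimethylsilyl)oxy]-2-(phenylsulfanyl)oxane F2. Oxidation with mCPBA buffered by NaHCO3 at 0 °C returns to the route at 13.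

**Step 12.**
- What may go wrong: over-reduction, that is hydrogenolytic cleavage of the ring benzylic C1–O1 bond once the para-phenol is unmasked, or epimerisation at C1 by trace acid on the catalyst.
- Fallback: the protecting-group plan is changed so that the guaiacyl oxygen is still capped during hydrogenolysis and the last step is non-reductive.
  - Setting out from 14, silylation (TBSCl, imidazole, DMF) gives the aryl bromide (4-bromo-2-methoxyphenoxy)(tert-butyl)dimethylsilane F5.
  - As in step 10, F5 is converted into {4-[(tert-butyldimethylsilyl)oxy]-3-methoxyphenyl}magnesium bromide F6 and then {4-[(tert-butyldimethylsilyl)oxy]-3-methoxyphenyl}zinc bromide F7.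
  - Coupling with 13 gives the tris-silyl ether (2S,4R,6S)-6-[(1R)-2-[4-(benzyloxy)phenyl]-1-[(tert-butyldimethylsilyl)oxy]ethyl]-4-[(tert-butyldimethylsilyl)oxy]-2-{4-[(tert-butyldimethylsilyl)oxy]-3-methoxyphenyl}oxane F8.
  - Hydrogenolysis (H2, 10% Pd/C, EtOAc) removes the only benzyl ether, on the remote ring, giving the phenol 4-[(2R)-2-[(tert-butyldimethylsilyl)oxy]-2-[(2S,4R,6S)-4-[(tert-butyldimethylsilyl)oxy]-6-{4-[(tert-butyldimethylsilyl)oxy]-3-methoxyphenyl}oxan-2-yl]ethyl]phenol F9.
  - Bu4NF buffered with AcOH cleaves all three silyl ethers, returning at 20.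

## Further compounds

F1 | step 5 | (6S)-6-[(1R)-2-[4-(benzyloxy)phenyl]-1-[(tert-butyldimethylsilyl)oxy]ethyl]-2-methoxy-4-[(trimethylsilyl)oxy]-5,6-dihydro-2H-pyran (C2 epimers) | COC1C=C(O[Si](C)(C)C)C[C@H](O1)[C@H](O[Si](C)(C)C(C)(C)C)Cc1ccc(OCc2ccccc2)cc1
F2 | step 8 | (4S,6S)-6-[(1R)-2-[4-(benzyloxy)phenyl]-1-[(tert-butyldimethylsilyl)oxy]ethyl]-4-[(tert-butyldimethylsilyl)oxy]-2-(phenylsulfanyl)oxane (C2 epimers) | c1ccccc1SC1C[C@@H](O[Si](C)(C)C(C)(C)C)C[C@@H]([C@H](O[Si](C)(C)C(C)(C)C)Cc2ccc(OCc3ccccc3)cc2)O1
F3 | step 10 | (2S,6S)-2-[4-(benzyloxy)-3-methoxyphenyl]-6-[(1R)-2-[4-(benzyloxy)phenyl]-1-[(tert-butyldimethylsilyl)oxy]ethyl]oxan-4-one | COc1cc([C@@H]2CC(=O)C[C@@H]([C@H](O[Si](C)(C)C(C)(C)C)Cc3ccc(OCc4ccccc4)cc3)O2)ccc1OCc1ccccc1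
F4 | step 10 | (2S,4R,6S)-2-[4-(benzyloxy)-3-methoxyphenyl]-6-[(1R)-2-[4-(benzyloxy)phenyl]-1-[(tert-butyldimethylsilyl)oxy]ethyl]oxan-4-ol | COc1cc([C@@H]2C[C@@H](O)C[C@@H]([C@H](O[Si](C)(C)C(C)(C)C)Cc3ccc(OCc4ccccc4)cc3)O2)ccc1OCc1ccccc1
F5 | step 12 | (4-bromo-2-methoxyphenoxy)(tert-butyl)dimethylsilane | COc1cc(Br)ccc1O[Si](C)(C)C(C)(C)C
F6 | step 12 | {4-[(tert-butyldimethylsilyl)oxy]-3-methoxyphenyl}magnesium bromide | COc1cc([Mg]Br)ccc1O[Si](C)(C)C(C)(C)C
F7 | step 12 | {4-[(tert-butyldimethylsilyl)oxy]-3-methoxyphenyl}zinc bromide | COc1cc([Zn]Br)ccc1O[Si](C)(C)C(C)(C)C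
F8 | step 12 | (2S,4R,6S)-6-[(1R)-2-[4-(benzyloxy)phenyl]-1-[(tert-butyldimethylsilyl)oxy]ethyl]-4-[(tert-butyldimethylsilyl)oxy]-2-{4-[(tert-butyldimethylsilyl)oxy]-3-methoxyphenyl}oxane | COc1cc([C@@H]2C[C@@H](O[Si](C)(C)C(C)(C)C)C[C@@H]([C@H](O[Si](C)(C)C(C)(C)C)Cc3ccc(OCc4ccccc4)cc3)O2)ccc1O[Si](C)(C)C(C)(C)C
F9 | step 12 | 4-[(2R)-2-[(tert-butyldimethylsilyl)oxy]-2-[(2S,4R,6S)-4-[(tert-butyldimethylsilyl)oxy]-6-{4-[(tert-butyldimethylsilyl)oxy]-3-methoxyphenyl}oxan-2-yl]ethyl]phenol | COc1cc([C@@H]2C[C@@H](O[Si](C)(C)C(C)(C)C)C[C@@H]([C@H](O[Si](C)(C)C(C)(C)C)Cc3ccc(O)cc3)O2)ccc1O[Si](C)(C)C(C)(C)C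
A1 | alternative 1 | 2-(tert-butyldimethylsilyl)-1,3-dithiane | CC(C)(C)[Si](C)(C)C1SCCCS1
A2 | alternative 1 | (R)-2-[4-(benzyloxy)-3-methoxyphenyl]oxirane | COc1cc([C@@H]2CO2)ccc1OCc1ccccc1
A3 | alternative 1 | (R)-2-[(R)-1-(benzyloxy)-2-[4-(benzyloxy)phenyl]ethyl]oxirane | C1O[C@H]1[C@H](OCc1ccccc1)Cc1ccc(OCc2ccccc2)cc1
A4 | alternative 1 | (1S,5R,6R)-6-(benzyloxy)-1-[4-(benzyloxy)-3-methoxyphenyl]-7-[4-(benzyloxy)phenyl]-1-[(tert-butyldimethylsilyl)oxy]-5-hydroxyheptan-3-one 1,3-propanediyl dithioketal | COc1cc([C@@H](O[Si](C)(C)C(C)(C)C)CC2(SCCCS2)C[C@@H](O)[C@H](OCc3ccccc3)Cc3ccc(OCc4ccccc4)cc3)ccc1OCc1ccccc1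
A5 | alternative 2 | (3S,5R)-5-[2-[4-(benzyloxy)-3-methoxyphenyl]-2-hydroxyethyl]-3-hydroxyoxolan-2-one (either epimer at the benzylic carbinol) | COc1cc(C(O)C[C@@H]2C[C@H](O)C(=O)O2)ccc1OCc1ccccc1
A6 | alternative 2 | exo-3-[4-(benzyloxy)-3-methoxyphenyl]-2,6-dioxabicyclo[3.2.1]octan-7-one | COc1cc([C@@H]2C[C@@H]3C[C@@H](C(=O)O3)O2)ccc1OCc1ccccc1
A7 | alternative 3 | 2-{2-[4-(benzyloxy)-3-methoxyphenyl]-1,3-dioxolan-2-yl}acetaldehyde oxime | COc1cc(C2(CC=NO)OCCO2)ccc1OCc1ccccc1
A8 | alternative 3 | (R)-{[1-[4-(benzyloxy)phenyl]but-3-en-2-yl]oxy}(tert-butyl)dimethylsilane | C=C[C@H](O[Si](C)(C)C(C)(C)C)Cc1ccc(OCc2ccccc2)cc1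
A9 | alternative 3 | (5S)-3-({2-[4-(benzyloxy)-3-methoxyphenyl]-1,3-dioxolan-2-yl}methyl)-5-[(1R)-2-[4-(benzyloxy)phenyl]-1-[(tert-butyldimethylsilyl)oxy]ethyl]-4,5-dihydroisoxazole | COc1cc(C2(CC3=NO[C@@H](C3)[C@H](O[Si](C)(C)C(C)(C)C)Cc4ccc(OCc5ccccc5)cc4)OCCO2)ccc1OCc1ccccc1
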